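## The problem

Compound 18 is a 4-aryl-3,4-dihydrocoumarin (chroman-2-one numbering: O1, C2, C3, C4, C4a, C5 to C8, C8a). Benzo ring A carries the lactone oxygen at C8a, a free hydroxyl at C7 and an (E)-4-hydroxy-3-methoxystyryl arm (ring C) at C5; C4 carries a second 4-hydroxy-3-methoxyphenyl group (ring B). Ring A is therefore 1,2,3,5-tetrasubstituted, and C4a lies between C8a–O and the C5 styryl group, so the C4–C4a bond must be made at a doubly ortho-substituted carbon and without ambiguity against C6 and C8. C4, of R configuration, is the only stereocenter. It is a diarylmethine with no neighbouring stereo element, so a catalyst or reagent must set it, and the two aryl groups to be told apart differ mainly in ortho substitution. The electron-rich E-stilbene excludes hydrogenolysis, peracids and strong acid, the two guaiacyl methyl ethers exclude ether cleavage of the BBr3 kind, and the lactone opens in alcohols and base. Once the phenols ortho (C8a) and para (ring B) to C4 are free, base can racemize C4 by retro-Michael loss of the enolate through a quinone methide, so the phenols stay masked until a final acidic step. The enabling feature is that C4 is bonded to C4a, to C1 of ring B and to C3, and neither aryl neighbour offers a β-hydrogen. C4 can therefore enter as the aldehyde carbon of vanillin in carbene form, between an aryl palladium (ring A) and a malonate (C3 and the future C2), and the organopalladium on the way cannot collapse by β-hydride elimination.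

## Retrosynthesis

**Lactone and phenol masks (18 ⇒ 17 ⇒ 16).** The O1–C2 acyl bond is cut and the four phenols are re-masked as methoxymethyl (MOM) ethers. Lactone 18 is the internal ester of hydroxy ester 17, so opening it leaves an acyclic 3,3-diarylpropanoate, 16. MOM is chosen because one aqueous acid treatment frees all four phenols and lets the C8a hydroxyl close the ring. Benzyl ethers would need hydrogenolysis beside the stilbene, methyl ethers could not be told from the two guaiacyl methoxy groups, and silyl ethers would be at risk from the alkoxide and the heating used earlier. The forward step must hydrolyse the acetals without protonating the stilbene and must run in a non-alcoholic medium so the lactone is not reopened.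

**One carboxyl more (16 ⇒ 15).** A methoxycarbonyl group is added back at C3, turning the acetate arm into a malonate, which is the soft carbon nucleophile that palladium chemistry wants. The forward step is a dealkoxycarbonylation under neutral conditions; C4 has no acidic hydrogen and no β leaving group while the phenols are masked, so it cannot epimerize.

**The key cut (15 ⇒ 10 + 12 + 13).** Both C4–C4a and C3–C4 are cut, leaving C4 as a carbene carbon that is released from hydrazone 12 as diazo compound 14. Two neighbouring cuts were weighed:
- Cutting only C4–C4a (acid-mediated hydroarylation of a cinnamate by the resorcinol ring) offers no handle for asymmetric induction and puts the stilbene in strong acid.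
- Cutting only the C4–ring B bond (conjugate addition of an arylmetal to a ring A cinnamate) is well known and is kept in reserve, but it needs a preformed acrylate and an arylboron reagent.

The double cut makes two bonds and the stereocenter from three simple pieces: achiral aryl bromide 10, hydrazone 12 and commercial malonate 13. The forward reaction must achieve oxidative addition at a hindered C–Br bond, carbene transfer faster than carbene side reactions, and ligand-controlled malonate attack at C4.

**The stilbene (10 ⇒ 3 + 9).** The Cα=Cβ double bond is cut into aldehyde 3 and benzylic phosphonate 9. A phosphonate olefination gives the E isomer and leaves the aryl bromide alone; a Heck disconnection would compete for the very C–Br bond the key step needs.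

**Ring A aldehyde (3 ⇒ 2 ⇒ 1).** The C4a–Br bond and the two acetal O–C bonds are cut. In symmetrical aldehyde 2 the two positions para to one acetal oxygen and ortho to the other are equivalent and become C4a; the position between both oxygens is crowded. The bromine is placed before any alkene exists.

**The phosphonate (9 ⇒ 8 ⇒ 6 ⇒ 5 ⇒ 4).** The C–P bond is cut to chloride 8, which comes from alcohol 6 through mesylate 7; 6 comes from aldehyde 5 and 5 from vanillin 4. Aldehyde 5 serves twice, here and for the hydrazone.

**The hydrazone (12 ⇒ 5 + 11).** The C=N bond is cut to aldehyde 5 and sulfonyl hydrazide 11, a simple condensation.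

## Roads not taken

**Alternative 1:** Asymmetric hydroacylation to an indanone, then oxygen insertion.
- Cut: O1 is removed from the lactone (Baeyer–Villiger retron) to give indanone A2, whose C2–C3 bond is then cut to aldehyde A1.
- Forward key step: a cationic monovalent rhodium complex such as [Rh((R)-BINAP)]ClO4 inserts into the aldehyde C–H bond of A1. The acyl rhodium hydride adds across the 1-arylvinyl group with hydrogen going to C4, and reductive elimination forms C2–C3, closing the five-membered ketone and setting C4 in A2. A peracid would then insert oxygen between C8a and C2.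
- Merits: enantioselective hydroacylation of 2-(1-arylvinyl)benzaldehydes to 3-arylindanones is an established reaction type. On precedent for the asymmetric event this road stands on firmer ground than step 9.
- Weak points: the oxygen insertion needs a peracid on a molecule that contains an electron-rich stilbene and silyloxy arenes, so epoxidation competes and the stilbene cannot be postponed without extra steps. A1 needs three contiguous carbon substituents on ring A (formyl, 1-arylvinyl, styryl), each from its own coupling, and two kinds of silyl ether. The 1-arylvinyl group is squeezed between two ortho groups, which slows alkene insertion and favours decarbonylation.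
- Comparison: the chosen plan has no oxidation after the stilbene is in place and takes the ring A pattern from bromination of a symmetrical aldehyde. Against the better precedent of this alternative it sets a reserve route of known chemistry that rejoins at 16.

**Alternative 2:** Polyketide-style aldol aromatization with lactonization.
- Cut: C4a–C5 and O1–C2, leading to the open-chain triketo ester A3.
- Forward key step: aqueous KOH forms the C4a enolate of A3, which adds to the C5 ketone and closes ring A; dehydration and enolization aromatize it. Acidification then acylates the new C8a hydroxyl with the C2 carboxyl to give A4, which differs from 18 by two MOM groups.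
- Merits: ring A and the lactone form in one operation, with no transition metal and no hindered aryl halide. In rings made per step this road is better than the chosen one, whose key step closes no ring.
- Weak points: the required C4a enolate is the least acidic site of A3, since C6 and C8 lie between two carbonyls. The C5 carbonyl is the least electrophilic because it is an enone. Michael and oxa-Michael closures onto the styryl enone compete with the aldol. A3 must be built by polyanion chemistry in the presence of that enone. C4 has to be set earlier by a separate asymmetric step, so the complexity-building step does not address the stereocenter.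
- Comparison: the chosen plan buys ring A, fixes its substitution by one bromination, and forms the stereocenter in the same step as the two new C–C bonds.

**Alternative 3:** Danheiser benzannulation of a chiral cyclobutenone.
- Cut: C8–C8a, C6–C7 and C4a–C8a, leading to cyclobutenone A5 and silyloxyalkyne A6.
- Forward key step: on heating, A5 opens to a vinylketene that adds A6. The new 4-vinylcyclobutenone reopens and the dienylketene closes by 6π electrocyclization to ring A, giving phenol A7 after tautomerization.
- Merits: the ring A pattern is fixed by construction, and the two ring A oxygens emerge differentiated with the C8a hydroxyl free for lactonization. The conditions are neutral and metal-free. In regiochemical certainty it is at least as good as the chosen plan.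
- Weak points: A5 must already contain ring B, ring C and the C4 stereocenter, so all the hard work moves into making a strained, thermally labile cyclobutenone. That would need a ketene–enyne cycloaddition with its own chemoselectivity problem and a separate asymmetric step. A6 has to be generated and used fresh. The vinylketene can also be trapped by the electron-rich stilbene of a second molecule.
- Comparison: the chosen plan reaches the same kind of late intermediate (16 against A7) from purchased arenes, and creates C4 in the convergent step, not before it.

Key step: step 9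

Assumption: the sense of induction of a biaryl bisphosphine in step 9 cannot be predicted for this new reaction; H8-BINAP is written as the working ligand, and the enantiomer that gives the (R) centre is chosen by trial.

## Route

Step 1
Reactants: 1 3,5-dihydroxybenzaldehyde
Product: 2 3,5-bis(methoxymethoxy)benzaldehyde
Conditions: MOMCl, iPr2NEt, DMF, 0 °C to rt
Reagents that add atoms: chloromethyl methyl ether, COCCl
Why: O-alkylation of both phenols (MOM protection) under amine base; the aldehyde is untouched.

Step 2
Reactants: 2 3,5-bis(methoxymethoxy)benzaldehyde
Product: 3 2-bromo-3,5-bis(methoxymethoxy)benzaldehyde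
Conditions: NBS, MeCN, 0 °C to rt, dark
Reagents that add atoms: N-bromosuccinimide, O=C1CCC(=O)N1Br
Why: Electrophilic aromatic bromination; the two equivalent positions para to one acetal oxygen and ortho to the other are the most activated and least crowded, as in the known bromination of 3,5-dialkoxybenzaldehydes, and NBS releases no free acid that would endanger the acetals.

Step 3
Reactants: 4 vanillin (4-hydroxy-3-methoxybenzaldehyde)
Product: 5 3-methoxy-4-(methoxymethoxy)benzaldehyde
Conditions: MOMCl, iPr2NEt, CH2Cl2, 0 °C to rt
Reagents that add atoms: chloromethyl methyl ether, COCCl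
Why: Standard MOM protection of a phenol.

Step 4
Reactants: 5 3-methoxy-4-(methoxymethoxy)benzaldehyde
Product: 6 [3-methoxy-4-(methoxymethoxy)phenyl]methanol
Conditions: NaBH4, MeOH, 0 °C
Reagents that add atoms: none
Why: Borohydride reduction of an aryl aldehyde; the acetal is inert to hydride.

Step 5
Reactants: 6 [3-methoxy-4-(methoxymethoxy)phenyl]methanol
Product: 8 4-(chloromethyl)-2-methoxy-1-(methoxymethoxy)benzene, via benzylic mesylate 7 (not isolated)
Conditions: MsCl, Et3N, CH2Cl2, 0 °C to rt
Reagents that add atoms: methanesulfonyl chloride, CS(=O)(=O)Cl
Why: Mesylation followed by in-flask nucleophilic substitution; the electron-rich benzylic mesylate is displaced by the chloride of the amine hydrochloride, a base-buffered way to p-alkoxybenzyl chlorides that spares the MOM group.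

Step 6
Reactants: 8 4-(chloromethyl)-2-methoxy-1-(methoxymethoxy)benzene
Product: 9 diethyl {[3-methoxy-4-(methoxymethoxy)phenyl]methyl}phosphonate
Conditions: P(OEt)3 (neat), 130 °C
Reagents that add atoms: triethyl phosphite, CCOP(OCC)OCC
Why: Michaelis–Arbuzov reaction of a benzylic chloride; the medium is neutral, and MOM-protected benzylic halides are routine substrates.

Step 7
Reactants: 3 2-bromo-3,5-bis(methoxymethoxy)benzaldehyde; 9 diethyl {[3-methoxy-4-(methoxymethoxy)phenyl]methyl}phosphonate
Product: 10 2-bromo-1,5-bis(methoxymethoxy)-3-{(E)-2-[3-methoxy-4-(methoxymethoxy)phenyl]ethenyl}benzene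
Conditions: KOtBu, THF, 0 °C to rt
Reagents that add atoms: none
Why: Horner–Wadsworth–Emmons olefination; a benzylic phosphonate anion and an aryl aldehyde add reversibly and eliminate to the E-stilbene, and the aryl bromide and the acetals are inert to the alkoxide at room temperature.

Step 8
Reactants: 5 3-methoxy-4-(methoxymethoxy)benzaldehyde; 11 p-toluenesulfonyl hydrazide
Product: 12 N'-{(E)-[3-methoxy-4-(methoxymethoxy)phenyl]methylidene}-4-methylbenzenesulfonohydrazide
Conditions: MeOH, 60 °C
Reagents that add atoms: none
Why: Condensation of an aldehyde with a sulfonyl hydrazide to the crystalline N-tosylhydrazone; no acid is added, so the MOM group is safe.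

Step 9
Reactants: 10 2-bromo-1,5-bis(methoxymethoxy)-3-{(E)-2-[3-methoxy-4-(methoxymethoxy)phenyl]ethenyl}benzene; 12 N'-{(E)-[3-methoxy-4-(methoxymethoxy)phenyl]methylidene}-4-methylbenzenesulfonohydrazide; 13 dimethyl malonate
Product: 15 dimethyl 2-[(R)-{2,4-bis(methoxymethoxy)-6-[(E)-2-(3-methoxy-4-(methoxymethoxy)phenyl)ethenyl]phenyl}[3-methoxy-4-(methoxymethoxy)phenyl]methyl]propanedioate, via aryldiazomethane 14 (not isolated)
Conditions: Pd2(dba)3 (5 mol %), H8-BINAP (12 mol %, its enantiomer chosen for the R centre of 15), LiOtBu (4 equiv), 13 (2 equiv), 12 (1.5 equiv, slow addition), 1,4-dioxane, 90 °C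
Reagents that add atoms: none
Why: Proposed new method: zerovalent palladium carrying the bisphosphine inserts into the C4a–Br bond of 10, LiOtBu converts 12 into aryldiazomethane 14 (Bamford–Stevens), the divalent arylpalladium bromide decomposes 14 to a palladium carbene, and 1,2-migration of ring A to the carbene carbon forms C4–C4a. The diarylmethyl palladium so formed has no β-hydrogen and rests as an η3-benzyl complex over ring B, whose ortho positions are free, until lithium dimethyl malonate attacks C4 on the face away from the metal, forming C3–C4 and returning zerovalent palladium. The closest known reaction types are the carbene cross-coupling of aryl bromides with N-tosylhydrazones, carbenylative three-component alkylations that end with malonate attack on an η3-allyl palladium, and the asymmetric benzylic alkylation of diarylmethyl carbonates by malonates under Pd/BINAP-type catalysis; their merger at a diarylmethyl carbon has not been shown. No ring closes in this step. C4 is the only new stereocenter and is under ligand control: either the migratory insertion fixes the configuration at the palladium-bound carbon and anti attack inverts it, or the two diastereomeric η3 complexes interconvert by palladium-for-palladium exchange and the faster-reacting one is drained. The step needs chemoselectivity for carbene capture over malonate α-arylation, carbene dimerization and cyclopropanation of the stilbene; the chelating ligand (which disfavours reductive elimination from an aryl palladium enolate), slow addition of 12 and the 1,2-diaryl substitution of the alkene should secure it. It also needs attack at the benzylic carbon in preference to the ring, which rearomatization secures, and the doubly ortho-blocked ring A helps enantio-discrimination because it cannot share the η3 binding.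

Step 10
Reactants: 15 dimethyl 2-[(R)-{2,4-bis(methoxymethoxy)-6-[(E)-2-(3-methoxy-4-(methoxymethoxy)phenyl)ethenyl]phenyl}[3-methoxy-4-(methoxymethoxy)phenyl]methyl]propanedioate
Product: 16 methyl (3R)-3-{2,4-bis(methoxymethoxy)-6-[(E)-2-(3-methoxy-4-(methoxymethoxy)phenyl)ethenyl]phenyl}-3-[3-methoxy-4-(methoxymethoxy)phenyl]propanoate
Conditions: LiCl, H2O, DMSO, 150 °C
Reagents that add atoms: none
Why: Krapcho dealkoxycarbonylation; chloride attacks one ester methyl, the carboxylate loses CO2 and water protonates the enolate. The medium is neutral, so the acetals and the stilbene survive, and C4 has neither an acidic hydrogen nor a β leaving group while the phenols are masked.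

Step 11
Reactants: 16 methyl (3R)-3-{2,4-bis(methoxymethoxy)-6-[(E)-2-(3-methoxy-4-(methoxymethoxy)phenyl)ethenyl]phenyl}-3-[3-methoxy-4-(methoxymethoxy)phenyl]propanoate
Product: 18 (4R)-7-hydroxy-4-(4-hydroxy-3-methoxyphenyl)-5-[(E)-2-(4-hydroxy-3-methoxyphenyl)ethenyl]-3,4-dihydro-2H-chromen-2-one, via tetraphenol methyl ester 17 (not isolated)
Conditions: 3 M aq. HCl, THF, 50 °C
Reagents that add atoms: none
Why: Acid hydrolysis of the four MOM acetals, then acid-catalysed lactonization of the C8a phenol onto the methyl ester; the six-membered closure is favoured by the C4 aryl and C5 styryl groups pressing the chain toward that phenol. THF–water is used in place of methanol so the lactone is not reopened, and C4 is not epimerizable under acid.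

## Compound list

1 | 3,5-dihydroxybenzaldehyde | O=Cc1cc(O)cc(O)c1 | starting material
2 | 3,5-bis(methoxymethoxy)benzaldehyde | COCOc1cc(C=O)cc(OCOC)c1 | intermediate
3 | 2-bromo-3,5-bis(methoxymethoxy)benzaldehyde | COCOc1cc(C=O)c(Br)c(OCOC)c1 | intermediate
4 | vanillin (4-hydroxy-3-methoxybenzaldehyde) | COc1cc(C=O)ccc1O | starting material
5 | 3-methoxy-4-(methoxymethoxy)benzaldehyde | COCOc1ccc(C=O)cc1OC | intermediate
6 | [3-methoxy-4-(methoxymethoxy)phenyl]methanol | COCOc1ccc(CO)cc1OC | intermediate
7 | 3-methoxy-4-(methoxymethoxy)benzyl methanesulfonate | COCOc1ccc(COS(C)(=O)=O)cc1OC | intermediate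
8 | 4-(chloromethyl)-2-methoxy-1-(methoxymethoxy)benzene | COCOc1ccc(CCl)cc1OC | intermediate
9 | diethyl {[3-methoxy-4-(methoxymethoxy)phenyl]methyl}phosphonate | CCOP(=O)(Cc1ccc(OCOC)c(OC)c1)OCC | intermediate
10 | 2-bromo-1,5-bis(methoxymethoxy)-3-{(E)-2-[3-methoxy-4-(methoxymethoxy)phenyl]ethenyl}benzene | COCOc1cc(OCOC)c(Br)c(/C=C/c2ccc(OCOC)c(OC)c2)c1 | intermediate
11 | p-toluenesulfonyl hydrazide (4-methylbenzenesulfonohydrazide) | Cc1ccc(cc1)S(=O)(=O)NN | starting material
12 | N'-{(E)-[3-methoxy-4-(methoxymethoxy)phenyl]methylidene}-4-methylbenzenesulfonohydrazide | Cc1ccc(cc1)S(=O)(=O)N/N=C/c1ccc(OCOC)c(OC)c1 | intermediate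
13 | dimethyl malonate (dimethyl propanedioate) | COC(=O)CC(=O)OC | starting material
14 | 4-(diazomethyl)-2-methoxy-1-(methoxymethoxy)benzene | COCOc1ccc(C=[N+]=[N-])cc1OC | intermediate
15 | dimethyl 2-[(R)-{2,4-bis(methoxymethoxy)-6-[(E)-2-(3-methoxy-4-(methoxymethoxy)phenyl)ethenyl]phenyl}[3-methoxy-4-(methoxymethoxy)phenyl]methyl]propanedioate | COCOc1cc(OCOC)c([C@@H](c2ccc(OCOC)c(OC)c2)C(C(=O)OC)C(=O)OC)c(/C=C/c2ccc(OCOC)c(OC)c2)c1 | intermediate
16 | methyl (3R)-3-{2,4-bis(methoxymethoxy)-6-[(E)-2-(3-methoxy-4-(methoxymethoxy)phenyl)ethenyl]phenyl}-3-[3-methoxy-4-(methoxymethoxy)phenyl]propanoate | COCOc1cc(OCOC)c([C@@H](c2ccc(OCOC)c(OC)c2)CC(=O)OC)c(/C=C/c2ccc(OCOC)c(OC)c2)c1 | intermediate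
17 | methyl (3R)-3-{2,4-dihydroxy-6-[(E)-2-(4-hydroxy-3-methoxyphenyl)ethenyl]phenyl}-3-(4-hydroxy-3-methoxyphenyl)propanoate | Oc1cc(O)c([C@@H](c2ccc(O)c(OC)c2)CC(=O)OC)c(/C=C/c2ccc(O)c(OC)c2)c1 | intermediate
18 | (4R)-7-hydroxy-4-(4-hydroxy-3-methoxyphenyl)-5-[(E)-2-(4-hydroxy-3-methoxyphenyl)ethenyl]-3,4-dihydro-2H-chromen-2-one | COc1cc(/C=C/c2cc(O)cc3c2[C@@H](c2ccc(O)c(OC)c2)CC(=O)O3)ccc1O | target

## Step count and risks

Total: 11 steps. Longest linear sequence: 8 steps, from vanillin 4 through steps 3, 4, 5, 6, 7, 9, 10 and 11 to 18.

**Step 9 (key step, proposed new method).** Three things are most likely to go wrong.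
- Oxidative addition at the doubly ortho-substituted, electron-rich C–Br bond may be slow, so the diazo compound is consumed by carbene dimerization or azine formation before an aryl palladium is there to take it.
- Outer-sphere attack of the malonate at the congested C4 may be slow, leaving the benzyl palladium to be reduced or to add across the neighbouring alkene.
- Enantioselectivity may be poor because two events, aryl migration and anti attack after possible face exchange, both bear on the configuration and need not favour the same sense.

The fallback uses known chemistry and leaves the route at 10. A Mizoroki–Heck reaction of 10 with methyl acrylate (Pd(OAc)2, P(o-tol)3, Et3N, DMF, 100 °C) should give the ring A methyl cinnamate F1. Commercial 2-methoxy-4-(4,4,5,5-tetramethyl-1,3,2-dioxaborolan-2-yl)phenol is protected with MOMCl and iPr2NEt to give the ring B pinacol boronate F2. A rhodium-catalysed asymmetric 1,4-addition of F2 to F1 ([RhCl(C2H4)2]2 with a chiral 2,5-diarylbicyclo[2.2.2]octadiene, catalytic aqueous KOH, dioxane, 50 °C) then forms the C4–ring B bond and sets C4. This is the established route to 3,3-diarylpropanoates, and the diene enantiomer is chosen to give the R centre. The fallback comes back to the route at 16, so step 10 is not needed.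

**Step 2.** Over-bromination at the second equivalent position, or acid-promoted loss of an acetal from traces of HBr, could lower the yield, since the ring is deactivated by the formyl group and may need longer reaction times. Fallback from 2: reduction with NaBH4 gives [3,5-bis(methoxymethoxy)phenyl]methanol F3. Its more electron-rich ring should take NBS at low temperature to give [2-bromo-3,5-bis(methoxymethoxy)phenyl]methanol F4, and MnO2 in CH2Cl2 oxidizes F4 back to the aldehyde level, returning to the route at 3.

**Step 6.** At 130 °C the electron-rich benzylic chloride may alkylate its own arene ring (Friedel–Crafts self-condensation), and an acetal may be lost. Fallback from 8: PPh3 in toluene at 90 °C gives the benzylic phosphonium chloride F5 at lower temperature. Wittig reaction of F5 with 3 (KOtBu, THF) gives the stilbene as a mixture with the Z-stilbene F6, and catalytic PhSSPh in refluxing THF isomerizes the mixture to the E isomer. The fallback returns to the route at 10 and replaces steps 6 and 7.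

**Step 11.** Three processes threaten the last step:
- protonation of the electron-rich stilbene, followed by cyclization onto ring B or oligomerization;
- capture of the released formaldehyde by the resorcinol ring;
- incomplete ring closure of the hydroxy ester.

Fallback from 16: saponification with LiOH in THF–water gives the protected 3,3-diarylpropanoic acid F7; base is safe here because the phenols are still masked. Brief treatment of F7 with dilute aqueous HCl in THF at room temperature removes the acetals, and the free tetrahydroxy acid F8 closes onto the C8a phenol with loss of water, if necessary helped by a carbodiimide (EDC, THF). The fallback returns to the route at 18.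

## Further compounds

F1 | step 9 | methyl (2E)-3-{2,4-bis(methoxymethoxy)-6-[(E)-2-(3-methoxy-4-(methoxymethoxy)phenyl)ethenyl]phenyl}prop-2-enoate | COCOc1cc(OCOC)c(/C=C/C(=O)OC)c(/C=C/c2ccc(OCOC)c(OC)c2)c1
F2 | step 9 | 2-[3-methoxy-4-(methoxymethoxy)phenyl]-4,4,5,5-tetramethyl-1,3,2-dioxaborolane | COCOc1ccc(cc1OC)B1OC(C)(C)C(C)(C)O1
F3 | step 2 | [3,5-bis(methoxymethoxy)phenyl]methanol | COCOc1cc(CO)cc(OCOC)c1
F4 | step 2 | [2-bromo-3,5-bis(methoxymethoxy)phenyl]methanol | COCOc1cc(CO)c(Br)c(OCOC)c1
F5 | step 6 | {[3-methoxy-4-(methoxymethoxy)phenyl]methyl}triphenylphosphonium chloride | COCOc1ccc(C[P+](c2ccccc2)(c2ccccc2)c2ccccc2)cc1OC.[Cl-]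
F6 | step 6 | 2-bromo-1,5-bis(methoxymethoxy)-3-{(Z)-2-[3-methoxy-4-(methoxymethoxy)phenyl]ethenyl}benzene | COCOc1cc(OCOC)c(Br)c(/C=C\c2ccc(OCOC)c(OC)c2)c1
F7 | step 11 | (3R)-3-{2,4-bis(methoxymethoxy)-6-[(E)-2-(3-methoxy-4-(methoxymethoxy)phenyl)ethenyl]phenyl}-3-[3-methoxy-4-(methoxymethoxy)phenyl]propanoic acid | COCOc1cc(OCOC)c([C@@H](c2ccc(OCOC)c(OC)c2)CC(=O)O)c(/C=C/c2ccc(OCOC)c(OC)c2)c1
F8 | step 11 | (3R)-3-{2,4-dihydroxy-6-[(E)-2-(4-hydroxy-3-methoxyphenyl)ethenyl]phenyl}-3-(4-hydroxy-3-methoxyphenyl)propanoic acid | Oc1cc(O)c([C@@H](c2ccc(O)c(OC)c2)CC(=O)O)c(/C=C/c2ccc(O)c(OC)c2)c1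
A1 | alternative 1 | 2-{1-[4-(tert-butyldimethylsilyloxy)-3-methoxyphenyl]ethenyl}-3-{(E)-2-[4-(tert-butyldimethylsilyloxy)-3-methoxyphenyl]ethenyl}-5-(triisopropylsilyloxy)benzaldehyde | O=Cc1cc(O[Si](C(C)C)(C(C)C)C(C)C)cc(/C=C/c2ccc(O[Si](C)(C)C(C)(C)C)c(OC)c2)c1C(=C)c1ccc(O[Si](C)(C)C(C)(C)C)c(OC)c1
A2 | alternative 1 | (3R)-3-[4-(tert-butyldimethylsilyloxy)-3-methoxyphenyl]-4-{(E)-2-[4-(tert-butyldimethylsilyloxy)-3-methoxyphenyl]ethenyl}-6-(triisopropylsilyloxy)indan-1-one | COc1cc(/C=C/c2cc(O[Si](C(C)C)(C(C)C)C(C)C)cc3c2[C@@H](c2ccc(O[Si](C)(C)C(C)(C)C)c(OC)c2)CC3=O)ccc1O[Si](C)(C)C(C)(C)C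
A3 | alternative 2 | methyl (3R,10E)-3,11-bis[3-methoxy-4-(methoxymethoxy)phenyl]-5,7,9-trioxoundec-10-enoate | COC(=O)C[C@H](c1ccc(OCOC)c(OC)c1)CC(=O)CC(=O)CC(=O)/C=C/c1ccc(OCOC)c(OC)c1
A4 | alternative 2 | (4R)-7-hydroxy-4-[3-methoxy-4-(methoxymethoxy)phenyl]-5-{(E)-2-[3-methoxy-4-(methoxymethoxy)phenyl]ethenyl}-3,4-dihydro-2H-chromen-2-one | COc1cc(/C=C/c2cc(O)cc3c2[C@@H](c2ccc(OCOC)c(OC)c2)CC(=O)O3)ccc1OCOC
A5 | alternative 3 | methyl 3-[4-(tert-butyldimethylsilyloxy)-3-methoxyphenyl]-3-(2-{(E)-2-[4-(tert-butyldimethylsilyloxy)-3-methoxyphenyl]ethenyl}-4-oxocyclobut-2-en-1-yl)propanoate, side-chain centre arranged as C4 of 18, ring centre either way | O=C1C=C(/C=C/c2ccc(O[Si](C)(C)C(C)(C)C)c(OC)c2)C1[C@@H](c1ccc(O[Si](C)(C)C(C)(C)C)c(OC)c1)CC(=O)OC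
A6 | alternative 3 | (triisopropylsilyloxy)ethyne | C#CO[Si](C(C)C)(C(C)C)C(C)C
A7 | alternative 3 | methyl (3R)-3-[4-(tert-butyldimethylsilyloxy)-3-methoxyphenyl]-3-{2-hydroxy-6-[(E)-2-(4-(tert-butyldimethylsilyloxy)-3-methoxyphenyl)ethenyl]-4-(triisopropylsilyloxy)phenyl}propanoate | Oc1cc(O[Si](C(C)C)(C(C)C)C(C)C)cc(/C=C/c2ccc(O[Si](C)(C)C(C)(C)C)c(OC)c2)c1[C@@H](c1ccc(O[Si](C)(C)C(C)(C)C)c(OC)c1)CC(=O)OC
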